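**Plan**
1. Ring A is a pentasubstituted resorcinol monomethyl ether: C1 (OMe) and C3 (OH) flank the only unsubstituted carbon C2, while C4, C5 and C6 carry 4-hydroxybenzyl, the CH2CH2–ring B chain and a second, identical 4-hydroxybenzyl. A cyclobutenone/alkoxyacetylene benzannulation delivers exactly this pattern.
2. Retrosynthesis: the four O–benzyl bonds go first; ring A is then cut at C2–C3 and C1–C6 (with C3–C4 opened) into methoxyacetylene (C1, C2, OMe) and a 2,4-dibenzyl-3-alkylcyclobutenone (C3–C6 and the phenol oxygen).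
3. The cyclobutenone is cut at the bond from its C3 to the chain (alkyllithium addition to a 3-ethoxycyclobutenone, then acid transposition). The 3-ethoxycyclobutenone is cut into two molecules of one ynol ether, made from ethoxyacetylene and 4-(benzyloxy)benzyl chloride.
4. The ring B iodide goes back to 4-bromo-2-hydroxybenzaldehyde and 1-(benzyloxy)-4-bromobenzene (diarylmethane C–C bond) and ethylene oxide (two-carbon chain).
5. Forward: ring B fragment (steps 1–5), four-membered ring (steps 6–7), chain joined (step 8), methoxyacetylene (step 9), ring A closed (step 10), debenzylation (step 11).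
6. Stereochemistry: the target is achiral; every sp3 centre met on the way (carbinol, cyclobutenones, annulation intermediates) is racemic and is erased.

Key step: step 10

Remark: methoxyacetylene is not relied on as a catalogue item and is prepared in the route; every phenol except the one created by the annulation is carried as its benzyl ether, so one hydrogenolysis ends the synthesis.

**Route**

Step 1
Reactants: 1 4-bromo-2-hydroxybenzaldehyde
Product: 2 2-(benzyloxy)-4-bromobenzaldehyde
Conditions: BnBr, K2CO3, DMF, rt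
Reagents that add atoms: benzyl bromide, BrCc1ccccc1
Why: Williamson etherification of the acidic salicylaldehyde phenol under carbonate is routine and leaves the aldehyde and the aryl bromide untouched.

Step 2
Reactants: 3 1-(benzyloxy)-4-bromobenzene; 2 2-(benzyloxy)-4-bromobenzaldehyde
Product: 5 [2-(benzyloxy)-4-bromophenyl][4-(benzyloxy)phenyl]methanol (racemic), via arylmagnesium bromide 4 (not isolated)
Conditions: 3, Mg, THF, reflux; then 2, 0 °C; aq. NH4Cl
Reagents that add atoms: none
Why: Grignard addition of the arylmagnesium bromide to the aldehyde should give the diaryl carbinol, since the aryl bromide of 2 does not exchange with an arylmagnesium halide at 0 °C; the carbinol centre is racemic and is removed in step 3.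

Step 3
Reactants: 5 [2-(benzyloxy)-4-bromophenyl][4-(benzyloxy)phenyl]methanol
Product: 6 2-(benzyloxy)-1-[4-(benzyloxy)benzyl]-4-bromobenzene
Conditions: Et3SiH, TFA, CH2Cl2, 0 °C
Reagents that add atoms: none
Why: Ionic hydrogenation: the benzhydryl cation, stabilised by an ortho and a para alkoxy group, forms at 0 °C and is trapped by silane hydride faster than benzyl ethers are cleaved.

Step 4
Reactants: 6 2-(benzyloxy)-1-[4-(benzyloxy)benzyl]-4-bromobenzene
Product: 8 2-{3-(benzyloxy)-4-[4-(benzyloxy)benzyl]phenyl}ethan-1-ol, via aryllithium 7 (not isolated)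
Conditions: n-BuLi, THF, −78 °C; ethylene oxide (excess), −78 °C to rt; aq. NH4Cl
Reagents that add atoms: ethylene oxide, C1CO1
Why: Bromine–lithium exchange at −78 °C outruns benzylic deprotonation, and nucleophilic ring opening of ethylene oxide by the aryllithium gives the primary 2-arylethanol in one operation.

Step 5
Reactants: 8 2-{3-(benzyloxy)-4-[4-(benzyloxy)benzyl]phenyl}ethan-1-ol
Product: 9 2-(benzyloxy)-1-[4-(benzyloxy)benzyl]-4-(2-iodoethyl)benzene
Conditions: I2, PPh3, imidazole, CH2Cl2, 0 °C to rt
Reagents that add atoms: iodine, II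
Why: Appel-type iodination converts the primary alcohol into the iodide by SN2 displacement of the alkoxyphosphonium under nearly neutral conditions that spare the benzyl ethers.

Step 6
Reactants: 10 ethoxyacetylene; 11 4-(benzyloxy)benzyl chloride
Product: 13 1-(benzyloxy)-4-(3-ethoxyprop-2-yn-1-yl)benzene, via lithium ethoxyacetylide 12 (not isolated)
Conditions: 10, n-BuLi, THF, −78 °C; then 11, DMPU, −78 °C to rt
Reagents that add atoms: none
Why: SN2 C-alkylation of the lithium alkoxyacetylide by the reactive 4-alkoxybenzyl chloride in THF/DMPU should give the ynol ether, the acetylide being too weak a base to isomerise the product to an allenyl ether.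

Step 7
Reactants: 13 1-(benzyloxy)-4-(3-ethoxyprop-2-yn-1-yl)benzene (two molecules)
Product: 15 2,4-bis[4-(benzyloxy)benzyl]-3-ethoxycyclobut-2-en-1-one (racemic), via aldoketene 14 (not isolated)
Conditions: toluene (concentrated), 110 °C, N2
Reagents that add atoms: none
Why: Thermal retro-ene fragmentation of a 1-ethoxyalk-1-yne releases ethene and the aldoketene, which is captured by a second molecule of the ynol ether in a polarity-controlled ketene–alkyne [2+2] cycloaddition (benzyl-bearing alkyne carbon to the ketene carbonyl carbon), the classical entry to 2,4-dialkyl-3-ethoxycyclobutenones; the ketene forms slowly beside excess ketenophile, so dimerisation is disfavoured, and the one sp3 centre is racemic.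

Step 8
Reactants: 9 2-(benzyloxy)-1-[4-(benzyloxy)benzyl]-4-(2-iodoethyl)benzene; 15 2,4-bis[4-(benzyloxy)benzyl]-3-ethoxycyclobut-2-en-1-one
Product: 18 2,4-bis[4-(benzyloxy)benzyl]-3-(2-{3-(benzyloxy)-4-[4-(benzyloxy)benzyl]phenyl}ethyl)cyclobut-2-en-1-one (racemic), via alkyllithium 16 (not isolated), via tertiary carbinol 17 (not isolated)
Conditions: 9, t-BuLi (2 equiv), Et2O, −78 °C; then 15, THF, −78 °C; then 1 M aq. HCl, 0 °C to rt
Reagents that add atoms: water, O
Why: Iodine–lithium exchange gives the primary alkyllithium, which adds 1,2 to the vinylogous ester (C4–H is not removed because its enolate would be an antiaromatic cyclobutadienolate), and acid hydrolysis of the ethoxy allylic carbinol with loss of ethanol (Stork–Danheiser-type 1,3-carbonyl transposition) should give the 3-alkylcyclobutenone; as the two benzyl groups are identical, addition–elimination at C3 would give the same constitution, and C4 stays racemic.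

Step 9
Reactants: 19 chloroacetaldehyde dimethyl acetal
Product: 21 methoxyacetylene, via sodium methoxyacetylide 20 (not isolated)
Conditions: NaNH2 (3 equiv), liq. NH3, −33 °C; then H2O, −70 °C; distilled into cold toluene
Reagents that add atoms: none
Why: Twofold base-induced elimination (methanol, then HCl) from the chloroacetal with sodium amide gives the sodium alkoxyacetylide, protonated on aqueous quench, which is the standard alkoxyacetylene preparation; the volatile product is kept as a cold toluene solution.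

Step 10
Reactants: 18 2,4-bis[4-(benzyloxy)benzyl]-3-(2-{3-(benzyloxy)-4-[4-(benzyloxy)benzyl]phenyl}ethyl)cyclobut-2-en-1-one; 21 methoxyacetylene
Product: 26 2,4-bis[4-(benzyloxy)benzyl]-3-(2-{3-(benzyloxy)-4-[4-(benzyloxy)benzyl]phenyl}ethyl)-5-methoxyphenol, via vinylketene 22 (not isolated), via vinylcyclobutenone 23 (not isolated), via dienylketene 24 (not isolated), via cyclohexadienone 25 (not isolated)
Conditions: 21 (4 equiv, toluene solution), sealed tube, 80 °C then 110 °C
Reagents that add atoms: none
Why: Heating opens 18 by 4π electrocyclic cleavage of its C1–C4 bond (ring A C3–C4) to the (E)-vinylketene 22, whose ketene C=C adds methoxyacetylene in a [2+2] cycloaddition that forms ring A bonds C2–C3 and C1–C6 (23); a second 4π opening gives dienylketene 24, which closes the six-membered ring A by thermal disrotatory 6π electrocyclisation (re-forming C3–C4) to dienone 25 and tautomerises to phenol 26. This is the Danheiser benzannulation of a cyclobutenone with an alkynyl ether, here in a heavily substituted case. No stereocentre remains, since the transient sp3 centres of 23 and 25 are racemic and vanish on aromatisation. The step needs regiocontrol in the [2+2], and the polarised ynol ether secures it: its nucleophilic CH carbon bonds to the ketene carbonyl carbon, so H ends ortho and OMe meta to the new hydroxyl, and the two oxygens are differentiated by origin without any selective methylation. Outward rotation of the C4 benzyl group in the first opening keeps its CH2 away from the ketene (no [1,5]-hydrogen shift), and a methyl ynol ether, unlike an ethyl one, has no β-hydrogen for retro-ene loss at 110 °C.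

Step 11
Reactants: 26 2,4-bis[4-(benzyloxy)benzyl]-3-(2-{3-(benzyloxy)-4-[4-(benzyloxy)benzyl]phenyl}ethyl)-5-methoxyphenol
Product: 27 2,4-bis(4-hydroxybenzyl)-3-{2-[3-hydroxy-4-(4-hydroxybenzyl)phenyl]ethyl}-5-methoxyphenol (target)
Conditions: H2 (1 atm), 10% Pd/C, EtOAc/MeOH, rt
Reagents that add atoms: none
Why: Catalytic hydrogenolysis cleaves the four aryl benzyl ethers, while the diarylmethane CH2 groups, the aryl methyl ether and the arenes are inert under 1 atm of hydrogen at room temperature.

**Compound list**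
(ArCH2 = 4-(benzyloxy)benzyl; RB = 2-{3-(benzyloxy)-4-[4-(benzyloxy)benzyl]phenyl}ethyl)

1 | 4-bromo-2-hydroxybenzaldehyde | O=Cc1ccc(Br)cc1O | starting material
2 | 2-(benzyloxy)-4-bromobenzaldehyde | O=Cc1ccc(Br)cc1OCc1ccccc1 | intermediate
3 | 1-(benzyloxy)-4-bromobenzene | Brc1ccc(OCc2ccccc2)cc1 | starting material
4 | [4-(benzyloxy)phenyl]magnesium bromide (formed in the flask) | Br[Mg]c1ccc(OCc2ccccc2)cc1 | intermediate
5 | [2-(benzyloxy)-4-bromophenyl][4-(benzyloxy)phenyl]methanol (racemic) | OC(c1ccc(OCc2ccccc2)cc1)c1ccc(Br)cc1OCc1ccccc1 | intermediate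
6 | 2-(benzyloxy)-1-[4-(benzyloxy)benzyl]-4-bromobenzene | Brc1ccc(Cc2ccc(OCc3ccccc3)cc2)c(OCc2ccccc2)c1 | intermediate
7 | {3-(benzyloxy)-4-[4-(benzyloxy)benzyl]phenyl}lithium (formed in the flask) | [Li]c1ccc(Cc2ccc(OCc3ccccc3)cc2)c(OCc2ccccc2)c1 | intermediate
8 | 2-{3-(benzyloxy)-4-[4-(benzyloxy)benzyl]phenyl}ethan-1-ol | OCCc1ccc(Cc2ccc(OCc3ccccc3)cc2)c(OCc2ccccc2)c1 | intermediate
9 | 2-(benzyloxy)-1-[4-(benzyloxy)benzyl]-4-(2-iodoethyl)benzene | ICCc1ccc(Cc2ccc(OCc3ccccc3)cc2)c(OCc2ccccc2)c1 | intermediate
10 | ethoxyacetylene | CCOC#C | starting material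
11 | 4-(benzyloxy)benzyl chloride | ClCc1ccc(OCc2ccccc2)cc1 | starting material
12 | lithium ethoxyacetylide (formed in the flask) | CCOC#C[Li] | intermediate
13 | 1-(benzyloxy)-4-(3-ethoxyprop-2-yn-1-yl)benzene | CCOC#CCc1ccc(OCc2ccccc2)cc1 | intermediate
14 | 3-[4-(benzyloxy)phenyl]prop-1-en-1-one, the aldoketene ArCH2–CH=C=O (formed in the flask) | O=C=CCc1ccc(OCc2ccccc2)cc1 | intermediate
15 | 2,4-bis[4-(benzyloxy)benzyl]-3-ethoxycyclobut-2-en-1-one (racemic) | CCOC1=C(Cc2ccc(OCc3ccccc3)cc2)C(=O)C1Cc1ccc(OCc2ccccc2)cc1 | intermediate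
16 | (2-{3-(benzyloxy)-4-[4-(benzyloxy)benzyl]phenyl}ethyl)lithium (formed in the flask) | [Li]CCc1ccc(Cc2ccc(OCc3ccccc3)cc2)c(OCc2ccccc2)c1 | intermediate
17 | 2,4-bis(ArCH2)-3-ethoxy-1-RB-cyclobut-2-en-1-ol (diastereomer mixture, formed in the flask as its lithium alkoxide) | CCOC1=C(Cc2ccc(OCc3ccccc3)cc2)C(O)(CCc2ccc(Cc3ccc(OCc4ccccc4)cc3)c(OCc3ccccc3)c2)C1Cc1ccc(OCc2ccccc2)cc1 | intermediate
18 | 2,4-bis[4-(benzyloxy)benzyl]-3-(2-{3-(benzyloxy)-4-[4-(benzyloxy)benzyl]phenyl}ethyl)cyclobut-2-en-1-one (racemic) | O=C1C(Cc2ccc(OCc3ccccc3)cc2)=C(CCc2ccc(Cc3ccc(OCc4ccccc4)cc3)c(OCc3ccccc3)c2)C1Cc1ccc(OCc2ccccc2)cc1 | intermediate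
19 | chloroacetaldehyde dimethyl acetal (2-chloro-1,1-dimethoxyethane) | COC(CCl)OC | starting material
20 | sodium methoxyacetylide (formed in the flask) | COC#C[Na] | intermediate
21 | methoxyacetylene | COC#C | intermediate
22 | (E)-vinylketene O=C=C(ArCH2)–C(RB)=CH–CH2Ar, ketene carbon and terminal ArCH2 trans (formed in the flask) | O=C=C(Cc1ccc(OCc2ccccc2)cc1)/C(CCc1ccc(Cc2ccc(OCc3ccccc3)cc2)c(OCc2ccccc2)c1)=C/Cc1ccc(OCc2ccccc2)cc1 | intermediate
23 | 4-(ArCH2)-3-methoxy-4-[(E)-1-RB-3-(4-benzyloxyphenyl)prop-1-en-2-yl-type alkenyl]cyclobut-2-en-1-one, i.e. the 4-vinylcyclobutenone from 22 and 21 (racemic, formed in the flask) | COC1=CC(=O)C1(Cc1ccc(OCc2ccccc2)cc1)/C(CCc1ccc(Cc2ccc(OCc3ccccc3)cc2)c(OCc2ccccc2)c1)=C/Cc1ccc(OCc2ccccc2)cc1 | intermediate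
24 | dienylketene O=C=CH–C(OMe)=C(ArCH2)–C(RB)=CH–CH2Ar, ketene CH and vinyl group cis on the central C=C, terminal C=C as in 22 (formed in the flask) | O=C=C/C(OC)=C(Cc1ccc(OCc2ccccc2)cc1)\C(CCc1ccc(Cc2ccc(OCc3ccccc3)cc2)c(OCc2ccccc2)c1)=C\Cc1ccc(OCc2ccccc2)cc1 | intermediate
25 | 4,6-bis(ArCH2)-3-methoxy-5-RB-cyclohexa-2,4-dien-1-one (racemic, formed in the flask) | COC1=CC(=O)C(Cc2ccc(OCc3ccccc3)cc2)C(CCc2ccc(Cc3ccc(OCc4ccccc4)cc3)c(OCc3ccccc3)c2)=C1Cc1ccc(OCc2ccccc2)cc1 | intermediate
26 | 2,4-bis[4-(benzyloxy)benzyl]-3-(2-{3-(benzyloxy)-4-[4-(benzyloxy)benzyl]phenyl}ethyl)-5-methoxyphenol | COc1cc(O)c(Cc2ccc(OCc3ccccc3)cc2)c(CCc2ccc(Cc3ccc(OCc4ccccc4)cc3)c(OCc3ccccc3)c2)c1Cc1ccc(OCc2ccccc2)cc1 | intermediate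
27 | 2,4-bis(4-hydroxybenzyl)-3-{2-[3-hydroxy-4-(4-hydroxybenzyl)phenyl]ethyl}-5-methoxyphenol (CNP0207338.0) | COc1cc(O)c(Cc2ccc(O)cc2)c(CCc2ccc(Cc3ccc(O)cc3)c(O)c2)c1Cc1ccc(O)cc1 | target

**Step count**
Total steps: 11. Longest linear sequence: 8 steps (1, 2, 3, 4, 5, 8, 10, 11).

**Steps most likely to fail**

1. Step 10. The gaseous alkyne may be lost to the headspace or oligomerise before it intercepts the crowded, fully substituted ketene 22, which may instead dimerise or O-acylate the phenol already formed. The fallback sets out from 21 and 18 and returns at 26. Methoxyacetylene 21 is C-silylated (n-BuLi, THF, −78 °C; Me3SiCl) to 1-methoxy-2-(trimethylsilyl)ethyne F1, a distillable liquid that can be used in large excess in refluxing toluene at ambient pressure. Its annulation with 18 forms the same ring bonds with the same polarity (silicon-bearing carbon to the ketene carbonyl carbon, the β-silicon effect reinforcing the oxygen) and should give 2,4-bis[4-(benzyloxy)benzyl]-3-(2-{3-(benzyloxy)-4-[4-(benzyloxy)benzyl]phenyl}ethyl)-5-methoxy-6-(trimethylsilyl)phenol F2. Ipso-protodesilylation of the doubly oxygen-activated C–Si bond with TBAF in wet THF then leads to 26.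

2. Step 7. The retro-ene fragmentation needs about 110 °C, where slow ring opening of 15 and its consumption by remaining ynol ether, or oligomerisation of the ketene late in the run, may erode the material. The fallback sets out from 13 and returns at 15, generating the same ketene 14 at 0 °C by dehydrochlorination. Purchased 3-[4-(benzyloxy)phenyl]propanoic acid F3 is converted with oxalyl chloride and catalytic DMF in CH2Cl2 into 3-[4-(benzyloxy)phenyl]propanoyl chloride F4. This is added slowly to 13 and Et3N in CH2Cl2 at 0 °C to rt, so that the polarity-controlled [2+2] cycloaddition gives 15 without heating.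

3. Step 8. Elimination or Wurtz coupling during the iodine–lithium exchange, benzylic metalation or Wittig rearrangement of benzyl ethers by the alkyllithium, or incomplete addition to the flanked carbonyl may spoil the coupling. The fallback sets out from 15 and 9 and returns at 18, replacing the carbonyl addition by a cross-coupling. Hydrolysis of 15 (aq. HCl, THF) gives the symmetrical vinylogous acid 2,4-bis[4-(benzyloxy)benzyl]-3-hydroxycyclobut-2-en-1-one F5. Tf2O and Et3N in CH2Cl2 at −78 °C convert it into 2,4-bis[4-(benzyloxy)benzyl]-3-oxocyclobut-1-en-1-yl trifluoromethanesulfonate F6. Iodide 9 is converted with zinc dust and LiCl in THF into (2-{3-(benzyloxy)-4-[4-(benzyloxy)benzyl]phenyl}ethyl)zinc iodide F7. Negishi coupling of F7 with F6 under Pd(PPh3)4 (a zerovalent palladium complex) in THF then gives 18 without any strongly basic organometallic.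

**Further compounds**
F1 | step 10 | 1-methoxy-2-(trimethylsilyl)ethyne | COC#C[Si](C)(C)C
F2 | step 10 | 2,4-bis[4-(benzyloxy)benzyl]-3-(2-{3-(benzyloxy)-4-[4-(benzyloxy)benzyl]phenyl}ethyl)-5-methoxy-6-(trimethylsilyl)phenol | COc1c([Si](C)(C)C)c(O)c(Cc2ccc(OCc3ccccc3)cc2)c(CCc2ccc(Cc3ccc(OCc4ccccc4)cc3)c(OCc3ccccc3)c2)c1Cc1ccc(OCc2ccccc2)cc1
F3 | step 7 | 3-[4-(benzyloxy)phenyl]propanoic acid (purchased) | OC(=O)CCc1ccc(OCc2ccccc2)cc1
F4 | step 7 | 3-[4-(benzyloxy)phenyl]propanoyl chloride | ClC(=O)CCc1ccc(OCc2ccccc2)cc1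
F5 | step 8 | 2,4-bis[4-(benzyloxy)benzyl]-3-hydroxycyclobut-2-en-1-one | OC1=C(Cc2ccc(OCc3ccccc3)cc2)C(=O)C1Cc1ccc(OCc2ccccc2)cc1
F6 | step 8 | 2,4-bis[4-(benzyloxy)benzyl]-3-oxocyclobut-1-en-1-yl trifluoromethanesulfonate | O=C1C(Cc2ccc(OCc3ccccc3)cc2)=C(OS(=O)(=O)C(F)(F)F)C1Cc1ccc(OCc2ccccc2)cc1
F7 | step 8 | (2-{3-(benzyloxy)-4-[4-(benzyloxy)benzyl]phenyl}ethyl)zinc iodide | I[Zn]CCc1ccc(Cc2ccc(OCc3ccccc3)cc2)c(OCc2ccccc2)c1
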